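**Convention and assumption (one line):** the SMILES is taken as written, including the cis-fused C3–C4 epoxide (so a Z-enone precursor); locants follow bicyclo[9.3.1]pentadecane numbering: ring-A alkene C1=C15, ketone C2, epoxide C3–C4, carbinol C7, ether carbon C8, quaternary C11, CHMe C12, carbinol C14, and "C20" for the CH2O carbon on C15; the target is (3R,4R,7R,8S,11R,12S,14R).

**Retrosynthetic overview**
1. Target 23 ⇐ Z-enone oxepane 22 (late nucleophilic epoxidation of C3=C4) ⇐ 7,8-epoxide 21 by transannular ether closure (C20–O onto C8).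
2. 21 ⇐ 12-membered dienone 20; key disconnection C1–C2 (alkenyl–acyl) gives iodo enal 19, closed by light-driven nickel/hydrogen-atom-transfer catalysis.
3. 19 ⇐ ring-A enone 12 by α-iodination, C20 addition, oxidative transposition and Luche reduction.
4. 12 ⇐ enone 4 (from (S)-carvone: conjugate methylation, dealkenylation) + homoallylic iodide 10 (from nerol); enolate alkylation creates quaternary C11.
5. Ring order: ring A (bought) → 12-membered carbocycle → oxepane → oxirane.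

**Route**

Step 1
Reactants: 1 (S)-(+)-carvone
Product: 2 (2S,3S,5S)-2,3-dimethyl-5-(prop-1-en-2-yl)cyclohexan-1-one
Conditions: MeMgBr, CuBr·SMe2 (5 mol %), THF, −40 to 0 °C; aqueous work-up
Reagents that add atoms: methylmagnesium bromide, C[Mg]Br
Why: Copper-catalysed conjugate addition delivers methyl axially, trans to the isopropenyl group bought in carvone, which fixes the future C12 centre; the α-methyl centre is epimerisable and is planarised again in step 7.

Step 2
Reactants: 2 (2S,3S,5S)-2,3-dimethyl-5-(prop-1-en-2-yl)cyclohexan-1-one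
Product: 4 (5S,6S)-5,6-dimethylcyclohex-2-en-1-one, via methoxy hydroperoxide 3 (not isolated)
Conditions: O3, MeOH/CH2Cl2, −78 °C; then Cu(OAc)2·H2O, FeSO4·7H2O, −20 °C to rt
Reagents that add atoms: none
Why: Ozonolysis in methanol followed by iron/copper-mediated alkoxy-radical β-scission and oxidative elimination (dealkenylative dehydrogenation) removes the isopropenyl group as methyl acetate and leaves the conjugated enone, the methyl-bearing C5 centre being untouched.

Step 3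
Reactants: 5 nerol
Product: 6 tert-butyl{[(2Z)-3,7-dimethylocta-2,6-dien-1-yl]oxy}dimethylsilane
Conditions: TBSCl, imidazole, CH2Cl2, rt
Reagents that add atoms: tert-butyldimethylsilyl chloride, CC(C)(C)[Si](C)(C)Cl
Why: Standard silylation; the 2Z alkene bought in nerol is carried through to become the cis-epoxide C3–C4.

Step 4
Reactants: 6 tert-butyl{[(2Z)-3,7-dimethylocta-2,6-dien-1-yl]oxy}dimethylsilane
Product: 7 (2E,6Z)-8-[(tert-butyldimethylsilyl)oxy]-2,6-dimethylocta-2,6-dienal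
Conditions: SeO2, pyridine, 1,4-dioxane, 80 °C
Reagents that add atoms: selenium dioxide, O=[Se]=O
Why: Riley allylic oxidation (ene reaction then [2,3] shift) is selective for the E-methyl of the terminal trisubstituted alkene and so fixes the E geometry of the future C7=C8 alkene.

Step 5
Reactants: 7 (2E,6Z)-8-[(tert-butyldimethylsilyl)oxy]-2,6-dimethylocta-2,6-dienal
Product: 8 tert-butyl{[(2Z,6E)-3,7-dimethylnona-2,6,8-trien-1-yl]oxy}dimethylsilane
Conditions: Ph3PCH3Br, KN(SiMe3)2, THF, −78 to 0 °C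
Reagents that add atoms: methyltriphenylphosphonium bromide (used as its ylide), C[P+](c1ccccc1)(c1ccccc1)c1ccccc1.[Br-]
Why: Wittig methylenation of the enal adds the carbon that becomes C10 without touching either trisubstituted alkene geometry.

Step 6
Reactants: 8 tert-butyl{[(2Z,6E)-3,7-dimethylnona-2,6,8-trien-1-yl]oxy}dimethylsilane
Product: 10 tert-butyl{[(2Z,6E)-9-iodo-3,7-dimethylnona-2,6-dien-1-yl]oxy}dimethylsilane, via B-alkyl-9-BBN 9 (not isolated)
Conditions: 9-BBN, THF, 0 °C to rt; then NaOMe, I2, MeOH, 0 °C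
Reagents that add atoms: iodine, [I][I]
Why: Anti-Markovnikov hydroboration is selective for the only monosubstituted alkene, and base-induced iodinolysis of the primary C–B bond gives the homoallylic iodide.

Step 7
Reactants: 4 (5S,6S)-5,6-dimethylcyclohex-2-en-1-one; 10 tert-butyl{[(2Z,6E)-9-iodo-3,7-dimethylnona-2,6-dien-1-yl]oxy}dimethylsilane
Product: 12 (5S,6R)-6-[(3E,7Z)-9-[(tert-butyldimethylsilyl)oxy]-3,7-dimethylnona-3,7-dien-1-yl]-5,6-dimethylcyclohex-2-en-1-one, via lithium dienolate 11 (not isolated)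
Conditions: LiN(iPr)2, THF, −78 °C; then 10, DMPU, −78 to 0 °C
Reagents that add atoms: none
Why: Kinetic α′-deprotonation and SN2 enolate alkylation; the iodide attacks the face anti to the adjacent C12 methyl (pseudoaxial through A(1,2) strain), giving quaternary C11 (R) with the two methyls cis, as in alkylations of 2,3-dimethylcyclohexanone enolates.

Step 8
Reactants: 12 (5S,6R)-6-[(3E,7Z)-9-[(tert-butyldimethylsilyl)oxy]-3,7-dimethylnona-3,7-dien-1-yl]-5,6-dimethylcyclohex-2-en-1-one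
Product: 13 (5S,6R)-6-[(3E,7Z)-9-[(tert-butyldimethylsilyl)oxy]-3,7-dimethylnona-3,7-dien-1-yl]-2-iodo-5,6-dimethylcyclohex-2-en-1-one
Conditions: I2, pyridine, CH2Cl2, 0 °C to rt
Reagents that add atoms: iodine, [I][I]
Why: Johnson α-iodination (pyridine conjugate addition, iodination, elimination) is done while the β-carbon is still unhindered; no stereocentre is touched.

Step 9
Reactants: 13 (5S,6R)-6-[(3E,7Z)-9-[(tert-butyldimethylsilyl)oxy]-3,7-dimethylnona-3,7-dien-1-yl]-2-iodo-5,6-dimethylcyclohex-2-en-1-one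
Product: 14 (5S,6R)-1-(tert-butoxymethyl)-6-[(3E,7Z)-9-[(tert-butyldimethylsilyl)oxy]-3,7-dimethylnona-3,7-dien-1-yl]-2-iodo-5,6-dimethylcyclohex-2-en-1-ol (C1 epimers)
Conditions: t-BuOMe, s-BuLi, t-BuOK, −78 °C; LiBr; then 13, THF, −78 °C
Reagents that add atoms: tert-butyl methyl ether (metalated in the flask to tert-butoxymethyllithium), COC(C)(C)C
Why: 1,2-addition of a hydroxymethyl-anion equivalent to the ketone brings in C20 with its oxygen already masked; the new carbinol centre is a mixture that is erased in step 10.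

Step 10
Reactants: 14 (5S,6R)-1-(tert-butoxymethyl)-6-[(3E,7Z)-9-[(tert-butyldimethylsilyl)oxy]-3,7-dimethylnona-3,7-dien-1-yl]-2-iodo-5,6-dimethylcyclohex-2-en-1-ol
Product: 15 (4R,5S)-3-(tert-butoxymethyl)-4-[(3E,7Z)-9-[(tert-butyldimethylsilyl)oxy]-3,7-dimethylnona-3,7-dien-1-yl]-2-iodo-4,5-dimethylcyclohex-2-en-1-one
Conditions: pyridinium chlorochromate [C5H5NH][CrO3Cl], 4 Å molecular sieves, CH2Cl2, rt
Reagents that add atoms: pyridinium chlorochromate, [O-][Cr](=O)(=O)Cl.c1cc[nH+]cc1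
Why: Dauben oxidative 1,3-transposition (chromate ester [3,3] shift, then oxidation) moves oxygen to C14 and creates the tetrasubstituted C1=C15 alkene bearing iodine and C20.

Step 11
Reactants: 15 (4R,5S)-3-(tert-butoxymethyl)-4-[(3E,7Z)-9-[(tert-butyldimethylsilyl)oxy]-3,7-dimethylnona-3,7-dien-1-yl]-2-iodo-4,5-dimethylcyclohex-2-en-1-one
Product: 16 (1R,4R,5S)-3-(tert-butoxymethyl)-4-[(3E,7Z)-9-[(tert-butyldimethylsilyl)oxy]-3,7-dimethylnona-3,7-dien-1-yl]-2-iodo-4,5-dimethylcyclohex-2-en-1-ol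
Conditions: NaBH4, CeCl3·7H2O, MeOH, −78 to −40 °C
Reagents that add atoms: none
Why: Luche 1,2-reduction; axial hydride delivery on the half-chair with the C12 methyl equatorial puts the hydroxyl cis to that methyl (the carvone to cis-carveol pattern), setting C14 (R).

Step 12
Reactants: 16 (1R,4R,5S)-3-(tert-butoxymethyl)-4-[(3E,7Z)-9-[(tert-butyldimethylsilyl)oxy]-3,7-dimethylnona-3,7-dien-1-yl]-2-iodo-4,5-dimethylcyclohex-2-en-1-ol
Product: 17 (1R,4R,5S)-3-(tert-butoxymethyl)-4-[(3E,7Z)-9-[(tert-butyldimethylsilyl)oxy]-3,7-dimethylnona-3,7-dien-1-yl]-2-iodo-4,5-dimethylcyclohex-2-en-1-yl acetate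
Conditions: Ac2O, pyridine, 4-(dimethylamino)pyridine (cat.), CH2Cl2, rt
Reagents that add atoms: acetic anhydride, CC(=O)OC(C)=O
Why: Acylation; the acetate deactivates the C14–H bond toward hydrogen-atom abstraction in step 15 and comes off by itself in step 18.

Step 13
Reactants: 17 (1R,4R,5S)-3-(tert-butoxymethyl)-4-[(3E,7Z)-9-[(tert-butyldimethylsilyl)oxy]-3,7-dimethylnona-3,7-dien-1-yl]-2-iodo-4,5-dimethylcyclohex-2-en-1-yl acetate
Product: 18 (1R,4R,5S)-3-(tert-butoxymethyl)-4-[(3E,7Z)-9-hydroxy-3,7-dimethylnona-3,7-dien-1-yl]-2-iodo-4,5-dimethylcyclohex-2-en-1-yl acetate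
Conditions: HF·pyridine, pyridine, THF, 0 °C
Reagents that add atoms: none
Why: Selective desilylation of the primary allylic silyl ether; the tert-butyl ether, acetate and alkenyl iodide are inert to buffered fluoride.

Step 14
Reactants: 18 (1R,4R,5S)-3-(tert-butoxymethyl)-4-[(3E,7Z)-9-hydroxy-3,7-dimethylnona-3,7-dien-1-yl]-2-iodo-4,5-dimethylcyclohex-2-en-1-yl acetate
Product: 19 (1R,4R,5S)-3-(tert-butoxymethyl)-4-[(3E,7Z)-3,7-dimethyl-9-oxonona-3,7-dien-1-yl]-2-iodo-4,5-dimethylcyclohex-2-en-1-yl acetate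
Conditions: MnO2, hexane/CH2Cl2, rt, dark
Reagents that add atoms: none
Why: Mild allylic oxidation to the enal with retention of the Z geometry (nerol to neral type).

Step 15
Reactants: 19 (1R,4R,5S)-3-(tert-butoxymethyl)-4-[(3E,7Z)-3,7-dimethyl-9-oxonona-3,7-dien-1-yl]-2-iodo-4,5-dimethylcyclohex-2-en-1-yl acetate
Product: 20 (3Z,7E,11R,12S,14R)-15-(tert-butoxymethyl)-4,8,11,12-tetramethyl-2-oxobicyclo[9.3.1]pentadeca-1(15),3,7-trien-14-yl acetate
Conditions: Ir[dF(CF3)ppy]2(dtbbpy)PF6 (2 mol %), NiBr2(dtbbpy) (20 mol %; dtbbpy = 4,4′-di-tert-butyl-2,2′-bipyridine), quinuclidine (20 mol %), K2CO3, 1,4-dioxane (1 mM), 450 nm LEDs, rt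
Reagents that add atoms: none
Why: Proposed new method: intramolecular formyl C–H alkenylation as a macrocyclisation — the photoexcited iridium complex oxidises quinuclidine to its radical cation, which abstracts the hydridic formyl hydrogen of the Z-enal (the σ-acyl radical is not conjugated with C3=C4, so it keeps the Z geometry and does not decarbonylate), zerovalent nickel inserts into the C1–I bond and captures the acyl radical, and reductive elimination from trivalent nickel forms the C1–C2 bond and closes the 12-membered ring directly at the ketone level under high dilution; the closest known reaction type is the intermolecular nickel/photoredox/hydrogen-atom-transfer coupling of aldehydes with aryl and alkyl bromides, together with Nozaki–Hiyama–Kishi macrocyclisations of alkenyl iodides onto aldehydes; no stereocentre is formed.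

Step 16
Reactants: 20 (3Z,7E,11R,12S,14R)-15-(tert-butoxymethyl)-4,8,11,12-tetramethyl-2-oxobicyclo[9.3.1]pentadeca-1(15),3,7-trien-14-yl acetate
Product: 21 (3Z,7R,8R,11R,12S,14R)-15-(tert-butoxymethyl)-7,8-epoxy-4,8,11,12-tetramethyl-2-oxobicyclo[9.3.1]pentadeca-1(15),3-dien-14-yl acetate
Conditions: mCPBA, CH2Cl2, −20 °C
Reagents that add atoms: 3-chloroperoxybenzoic acid, OOC(=O)c1cccc(Cl)c1
Why: Prilezhaev epoxidation touches only the isolated C7=C8 alkene (the other two are enone alkenes) and attacks its peripheral face, the inner face being the one turned toward ring A and C20, so the macrocycle built on C11/C12 controls C7 and C8.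

Step 17
Reactants: 21 (3Z,7R,8R,11R,12S,14R)-15-(tert-butoxymethyl)-7,8-epoxy-4,8,11,12-tetramethyl-2-oxobicyclo[9.3.1]pentadeca-1(15),3-dien-14-yl acetate
Product: 22 (3Z,7R,8S,11R,12S,14R)-8,20-epoxy-7-hydroxy-4,8,11,12-tetramethyl-2-oxobicyclo[9.3.1]pentadeca-1(15),3-dien-14-yl acetate
Conditions: BF3·OEt2 (20 mol %), CH2Cl2, −78 to −30 °C
Reagents that add atoms: none
Why: Acid-promoted transannular epoxide opening: the C20 ether oxygen attacks the tertiary C8 from the inner face with inversion (7-membered ring closure, net anti addition across the former E-alkene) and the oxonium ion loses isobutene, so C8 becomes S while C7 keeps its R configuration.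

Step 18
Reactants: 22 (3Z,7R,8S,11R,12S,14R)-8,20-epoxy-7-hydroxy-4,8,11,12-tetramethyl-2-oxobicyclo[9.3.1]pentadeca-1(15),3-dien-14-yl acetate
Product: 23 (3R,4R,7R,8S,11R,12S,14R)-3,4:8,20-diepoxy-7,14-dihydroxy-4,8,11,12-tetramethylbicyclo[9.3.1]pentadec-1(15)-en-2-one (target CNP0316768.3)
Conditions: H2O2 (30 % aq.), K2CO3, MeOH, 0 °C to rt
Reagents that add atoms: hydrogen peroxide, OO
Why: Weitz–Scheffer nucleophilic epoxidation: hydroperoxide adds to the less hindered trisubstituted C3=C4 enone (C1=C15 is tetrasubstituted) from the exposed face of the rigid tricycle and closes before C3–C4 rotation, which should give the cis (3R,4R) epoxide, while methanolysis frees the C14 hydroxyl.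

**Compound list**
1 | (S)-(+)-carvone, (5S)-2-methyl-5-(prop-1-en-2-yl)cyclohex-2-en-1-one | CC1=CC[C@H](C(C)=C)CC1=O | starting material
2 | (2S,3S,5S)-2,3-dimethyl-5-(prop-1-en-2-yl)cyclohexan-1-one (C2 epimerisable) | C[C@H]1C[C@H](C(C)=C)CC(=O)[C@H]1C | intermediate
3 | (2S,3S,5S)-5-(1-hydroperoxy-1-methoxyethyl)-2,3-dimethylcyclohexan-1-one | C[C@H]1C[C@H](C(C)(OC)OO)CC(=O)[C@H]1C | intermediate
4 | (5S,6S)-5,6-dimethylcyclohex-2-en-1-one (C6 epimerisable) | C[C@H]1CC=CC(=O)[C@H]1C | intermediate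
5 | nerol, (2Z)-3,7-dimethylocta-2,6-dien-1-ol | CC(C)=CCC/C(C)=C\CO | starting material
6 | tert-butyl{[(2Z)-3,7-dimethylocta-2,6-dien-1-yl]oxy}dimethylsilane | CC(C)=CCC/C(C)=C\CO[Si](C)(C)C(C)(C)C | intermediate
7 | (2E,6Z)-8-[(tert-butyldimethylsilyl)oxy]-2,6-dimethylocta-2,6-dienal | O=C/C(C)=C/CC/C(C)=C\CO[Si](C)(C)C(C)(C)C | intermediate
8 | tert-butyl{[(2Z,6E)-3,7-dimethylnona-2,6,8-trien-1-yl]oxy}dimethylsilane | C=C/C(C)=C/CC/C(C)=C\CO[Si](C)(C)C(C)(C)C | intermediate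
9 | 9-[(3E,7Z)-9-[(tert-butyldimethylsilyl)oxy]-3,7-dimethylnona-3,7-dien-1-yl]-9-borabicyclo[3.3.1]nonane | C(C/C(C)=C/CC/C(C)=C\CO[Si](C)(C)C(C)(C)C)B1C2CCCC1CCC2 | intermediate
10 | tert-butyl{[(2Z,6E)-9-iodo-3,7-dimethylnona-2,6-dien-1-yl]oxy}dimethylsilane | ICC/C(C)=C/CC/C(C)=C\CO[Si](C)(C)C(C)(C)C | intermediate
11 | lithium (3S)-2,3-dimethylcyclohexa-1,5-dien-1-olate | C[C@H]1CC=CC(O[Li])=C1C | intermediate
12 | (5S,6R)-6-[(3E,7Z)-9-[(tert-butyldimethylsilyl)oxy]-3,7-dimethylnona-3,7-dien-1-yl]-5,6-dimethylcyclohex-2-en-1-one | C[C@H]1CC=CC(=O)[C@]1(C)CC/C(C)=C/CC/C(C)=C\CO[Si](C)(C)C(C)(C)C | intermediate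
13 | (5S,6R)-6-[(3E,7Z)-9-[(tert-butyldimethylsilyl)oxy]-3,7-dimethylnona-3,7-dien-1-yl]-2-iodo-5,6-dimethylcyclohex-2-en-1-one | C[C@H]1CC=C(I)C(=O)[C@]1(C)CC/C(C)=C/CC/C(C)=C\CO[Si](C)(C)C(C)(C)C | intermediate
14 | (5S,6R)-1-(tert-butoxymethyl)-6-[(3E,7Z)-9-[(tert-butyldimethylsilyl)oxy]-3,7-dimethylnona-3,7-dien-1-yl]-2-iodo-5,6-dimethylcyclohex-2-en-1-ol (C1 epimers) | C[C@H]1CC=C(I)C(O)(COC(C)(C)C)[C@]1(C)CC/C(C)=C/CC/C(C)=C\CO[Si](C)(C)C(C)(C)C | intermediate
15 | (4R,5S)-3-(tert-butoxymethyl)-4-[(3E,7Z)-9-[(tert-butyldimethylsilyl)oxy]-3,7-dimethylnona-3,7-dien-1-yl]-2-iodo-4,5-dimethylcyclohex-2-en-1-one | C[C@H]1CC(=O)C(I)=C(COC(C)(C)C)[C@]1(C)CC/C(C)=C/CC/C(C)=C\CO[Si](C)(C)C(C)(C)C | intermediate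
16 | (1R,4R,5S)-3-(tert-butoxymethyl)-4-[(3E,7Z)-9-[(tert-butyldimethylsilyl)oxy]-3,7-dimethylnona-3,7-dien-1-yl]-2-iodo-4,5-dimethylcyclohex-2-en-1-ol | C[C@H]1C[C@@H](O)C(I)=C(COC(C)(C)C)[C@]1(C)CC/C(C)=C/CC/C(C)=C\CO[Si](C)(C)C(C)(C)C | intermediate
17 | (1R,4R,5S)-3-(tert-butoxymethyl)-4-[(3E,7Z)-9-[(tert-butyldimethylsilyl)oxy]-3,7-dimethylnona-3,7-dien-1-yl]-2-iodo-4,5-dimethylcyclohex-2-en-1-yl acetate | C[C@H]1C[C@@H](OC(C)=O)C(I)=C(COC(C)(C)C)[C@]1(C)CC/C(C)=C/CC/C(C)=C\CO[Si](C)(C)C(C)(C)C | intermediate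
18 | (1R,4R,5S)-3-(tert-butoxymethyl)-4-[(3E,7Z)-9-hydroxy-3,7-dimethylnona-3,7-dien-1-yl]-2-iodo-4,5-dimethylcyclohex-2-en-1-yl acetate | C[C@H]1C[C@@H](OC(C)=O)C(I)=C(COC(C)(C)C)[C@]1(C)CC/C(C)=C/CC/C(C)=C\CO | intermediate
19 | (1R,4R,5S)-3-(tert-butoxymethyl)-4-[(3E,7Z)-3,7-dimethyl-9-oxonona-3,7-dien-1-yl]-2-iodo-4,5-dimethylcyclohex-2-en-1-yl acetate | C[C@H]1C[C@@H](OC(C)=O)C(I)=C(COC(C)(C)C)[C@]1(C)CC/C(C)=C/CC/C(C)=C\C=O | intermediate
20 | (3Z,7E,11R,12S,14R)-15-(tert-butoxymethyl)-4,8,11,12-tetramethyl-2-oxobicyclo[9.3.1]pentadeca-1(15),3,7-trien-14-yl acetate | C[C@H]1C[C@@H](OC(C)=O)C2=C(COC(C)(C)C)[C@]1(C)CC/C(C)=C/CC/C(C)=C\C2=O | intermediate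
21 | (3Z,7R,8R,11R,12S,14R)-15-(tert-butoxymethyl)-7,8-epoxy-4,8,11,12-tetramethyl-2-oxobicyclo[9.3.1]pentadeca-1(15),3-dien-14-yl acetate | C[C@H]1C[C@@H](OC(C)=O)C2=C(COC(C)(C)C)[C@]1(C)CC[C@@]3(C)O[C@@H]3CC/C(C)=C\C2=O | intermediate
22 | (3Z,7R,8S,11R,12S,14R)-8,20-epoxy-7-hydroxy-4,8,11,12-tetramethyl-2-oxobicyclo[9.3.1]pentadeca-1(15),3-dien-14-yl acetate (oxepane C15–C20–O–C8–C9–C10–C11) | C[C@H]1C[C@@H](OC(C)=O)C2=C3CO[C@@](C)(CC[C@@]31C)[C@H](O)CC/C(C)=C\C2=O | intermediate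
23 | (3R,4R,7R,8S,11R,12S,14R)-3,4:8,20-diepoxy-7,14-dihydroxy-4,8,11,12-tetramethylbicyclo[9.3.1]pentadec-1(15)-en-2-one (CNP0316768.3) | C[C@H]1C[C@@H](O)C2=C3CO[C@@](C)(CC[C@@]31C)[C@H](O)CC[C@@]1(C)O[C@H]1C2=O | target

**Step count:** 18 steps in total; longest linear sequence 16 steps (nerol 5 to 23: steps 3–18).

**Steps most likely to fail, with fallbacks**

Step 15 (the new ring closure). The risks are hydrogen abstraction at allylic or ether C–H bonds instead of the formyl group, Z to E erosion of the enal under irradiation, and slow capture by the hindered alkenylnickel species. The fallback sets out from 19 and comes back at 20. A classical Nozaki–Hiyama–Kishi macrocyclisation (CrCl2, NiCl2 1 mol %, DMSO/THF, high dilution) gives the macrocyclic bis-allylic alcohol (3Z,7E,11R,12S,14R)-15-(tert-butoxymethyl)-2-hydroxy-4,8,11,12-tetramethylbicyclo[9.3.1]pentadeca-1(15),3,7-trien-14-yl acetate F1 as a C2 epimer mixture. Dess–Martin periodinane then oxidises it to 20.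

Step 16 (face of the macrocyclic epoxidation, which fixes C7 and C8). Peripheral attack is reliable, but which rotamer of the E-alkene reacts is not certain; the other rotamer would give the 7,8-bis-epimer. The fallback sets out from 20 and comes back at 23 by changing the order of the oxygenations, so that the epoxidation is run on a differently folded strap. H2O2/K2CO3/MeOH first gives the cis-epoxy ketone (3R,4R,7E,11R,12S,14R)-15-(tert-butoxymethyl)-3,4-epoxy-14-hydroxy-4,8,11,12-tetramethylbicyclo[9.3.1]pentadeca-1(15),7-dien-2-one F2. mCPBA then gives the bis-epoxide (3R,4R,7R,8R,11R,12S,14R)-15-(tert-butoxymethyl)-3,4:7,8-diepoxy-14-hydroxy-4,8,11,12-tetramethylbicyclo[9.3.1]pentadec-1(15)-en-2-one F3, and BF3·OEt2 closes the oxepane to give 23 directly.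

Step 18 (cis geometry and face of the enone epoxidation). The stepwise nucleophilic mechanism could leak to the trans epoxide or attack the other face. The fallback sets out from 20 and comes back at 23, and uses concerted electrophilic oxygen transfer, which cannot scramble the alkene geometry. Excess dimethyldioxirane (acetone, 0 °C to rt) epoxidises both C7=C8 and the Z-enone C3=C4, with no free alcohol present, to give the bis-epoxide acetate (3R,4R,7R,8R,11R,12S,14R)-15-(tert-butoxymethyl)-3,4:7,8-diepoxy-4,8,11,12-tetramethyl-2-oxobicyclo[9.3.1]pentadec-1(15)-en-14-yl acetate F4. BF3·OEt2 then gives the oxepane acetate (3R,4R,7R,8S,11R,12S,14R)-3,4:8,20-diepoxy-7-hydroxy-4,8,11,12-tetramethyl-2-oxobicyclo[9.3.1]pentadec-1(15)-en-14-yl acetate F5, and K2CO3/MeOH removes the acetate to give 23.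

**Further compounds**
F1 | step 15 | (3Z,7E,11R,12S,14R)-15-(tert-butoxymethyl)-2-hydroxy-4,8,11,12-tetramethylbicyclo[9.3.1]pentadeca-1(15),3,7-trien-14-yl acetate (C2 epimers) | C[C@H]1C[C@@H](OC(C)=O)C2=C(COC(C)(C)C)[C@]1(C)CC/C(C)=C/CC/C(C)=C\C2O
F2 | step 16 | (3R,4R,7E,11R,12S,14R)-15-(tert-butoxymethyl)-3,4-epoxy-14-hydroxy-4,8,11,12-tetramethylbicyclo[9.3.1]pentadeca-1(15),7-dien-2-one | C[C@H]1C[C@@H](O)C2=C(COC(C)(C)C)[C@]1(C)CC/C(C)=C/CC[C@@]3(C)O[C@H]3C2=O
F3 | step 16 | (3R,4R,7R,8R,11R,12S,14R)-15-(tert-butoxymethyl)-3,4:7,8-diepoxy-14-hydroxy-4,8,11,12-tetramethylbicyclo[9.3.1]pentadec-1(15)-en-2-one | C[C@H]1C[C@@H](O)C2=C(COC(C)(C)C)[C@]1(C)CC[C@@]4(C)O[C@@H]4CC[C@@]3(C)O[C@H]3C2=O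
F4 | step 18 | (3R,4R,7R,8R,11R,12S,14R)-15-(tert-butoxymethyl)-3,4:7,8-diepoxy-4,8,11,12-tetramethyl-2-oxobicyclo[9.3.1]pentadec-1(15)-en-14-yl acetate | C[C@H]1C[C@@H](OC(C)=O)C2=C(COC(C)(C)C)[C@]1(C)CC[C@@]4(C)O[C@@H]4CC[C@@]3(C)O[C@H]3C2=O
F5 | step 18 | (3R,4R,7R,8S,11R,12S,14R)-3,4:8,20-diepoxy-7-hydroxy-4,8,11,12-tetramethyl-2-oxobicyclo[9.3.1]pentadec-1(15)-en-14-yl acetate | C[C@H]1C[C@@H](OC(C)=O)C2=C3CO[C@@](C)(CC[C@@]31C)[C@H](O)CC[C@@]1(C)O[C@H]1C2=O
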